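Everything rests on cutting ring B at C1–C7 and C10=C11, which leaves ring A untouched. All of ring A (C1–C6), including the methyl-bearing C2=C3 alkene and the quaternary C6, is already present in α-cyclocitral, whose aldehyde carbon ends up as C11. Because C1–H is acidic and configurationally labile, both enantiomers can be merged in one flat dienamine. In one operation this chiral secondary dienamine bonds through C1 to methyl vinyl ketone and the unmasked keto aldehyde condenses, delivering ring B, two skeletal bonds and the spiro stereocentre. The precursor is simply the (R)-1-phenylethylamine imine of racemic α-cyclocitral. Afterwards ring B becomes the bromo(methyl)alkene and ring A the trans bromohydrin.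

Key step: step 2

Numbering used in the text: C1 is the spiro carbon. Ring A is C1, C2 (bears CH3), C3, C4, C5, C6 (CMe2). Ring B is C1, C7, C8, C9, C10, C11. The systematic names carry their own spiro[5.5]undecane locants.

Reading of the target: 1S,4S,5S. OH on C4 and Br on C5 are trans and both equatorial. Br lies on the face of ring A that carries C11, and OH on the face that carries C7.

Assumption: the dienamine is taken to react through the C11=C1 geometry with nitrogen on the C2 side, for which the (R)-amine should give (6R)-8. If the sense of induction proves opposite, the equally available (S)-amine is used and nothing else changes.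

Step 1
Reactants: 1 α-cyclocitral (racemic 2,6,6-trimethylcyclohex-2-ene-1-carbaldehyde); 2 (R)-1-phenylethylamine
Product: 3 (E)-N-[(2,6,6-trimethylcyclohex-2-en-1-yl)methylidene]-(1R)-1-phenylethanamine (both C1 epimers)
Conditions: 2 (1.05 equiv), 4 Å molecular sieves, toluene, 23 °C, 16 h; filtered, concentrated, used crude
Reagents that add atoms: none
Why: Condensation of an aldehyde with a primary amine over a drying agent is a routine imine formation, and the mixture of C1 epimers is of no consequence because C1 becomes planar in the next step.

Step 2
Reactants: 3 aldimine; 4 methyl vinyl ketone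
Product: 8 (6R)-7,11,11-trimethylspiro[5.5]undeca-1,7-dien-3-one, via dienamine 5 (not isolated), via keto aldimine 6 (not isolated), via keto aldehyde 7 (not isolated)
Conditions: 4 (2 equiv), 2,6-di-tert-butyl-4-methylphenol (1 mol %), toluene (2 M), 45 °C, 3–5 d; then AcOH/H2O/THF, 23 °C; then piperidine (0.3 equiv), 65 °C
Reagents that add atoms: water, O (its oxygen appears only in 7 and leaves again on dehydration)
Why: Proposed new method: imine 3 equilibrates with the flat secondary dienamine 5 (N–C11=C1–C2=C3), which wipes out the configuration at C1, and 5 is expected to bond through C1 to the CH2 terminus of 4 in a six-centre aza-ene transition state in which the N–H hydrogen passes to the α-carbon of the enone while C1–C7 forms, giving aldimine 6. The closest known reaction types are the deracemising Michael addition of 1-phenylethylamine imines of α-substituted cyclic ketones to electron-poor alkenes and the amine-mediated Robinson spiroannulation of α-branched aldehydes with 4, and neither has been shown for a nucleophilic carbon wedged between a quaternary carbon (C6) and a methyl-bearing sp2 carbon (C2). Aqueous acetic acid then frees keto aldehyde 7 and the auxiliary, and ring B closes by a 6-(enolendo)-exo-trig aldol addition of the methyl ketone carbon C10 to the formyl carbon C11 under piperidinium acetate catalysis, dehydration fixing C10=C11. C1 is the only new stereocentre and is controlled by the stereocentre of the amine: with its C–H bond in the enamine plane the phenyl group covers one face of C1, so that 4 arrives from the methyl side, which for the C11=C1 geometry with nitrogen on the side of the flat C2 leads to the 6R product. The step needs attack at C1 and not at the far more accessible C3, which is secured by the internal proton transfer, possible only when bonding occurs at C1, and by the fixed s-trans arrangement of C11=C1–C2=C3, which rules out a [4+2] addition. It also needs a single addition and configurational stability of the product, secured because 6 has no hydrogen on C1 from which an enamine could re-form and because the weakly acidic ring closure avoids the retro-Michael cleavage that strong base could trigger at the strained C1–C7 bond.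

Step 3
Reactants: 8 spiro dienone
Product: 9 (6R)-7,11,11-trimethylspiro[5.5]undeca-1,7-diene-3,9-dione (new ketone at C4)
Conditions: dirhodium tetrakis(caprolactamate) Rh2(C6H10NO)4 (1 mol %), t-BuOOH (70% in H2O, 5 equiv), ClCH2CH2Cl, 40 °C
Reagents that add atoms: tert-butyl hydroperoxide, CC(C)(C)OO
Why: This radical allylic C–H oxidation abstracts hydrogen with t-BuOO radicals, and C4H2 is the only secondary allylic position in 8 (C1 is quaternary and the electron-poor C10=C11 bond has no allylic hydrogen), just as in the familiar oxidation of α-ionone-type 2,6,6-trimethylcyclohex-2-enyl rings to their ring enones, while doing it at this stage also turns C2=C3 into an enone that is inert to the electrophilic bromine used later.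

Step 4
Reactants: 9 bis-enone
Product: 11 (6R)-2-bromo-7,11,11-trimethylspiro[5.5]undec-7-ene-3,9-dione (bromine on C10; both C10 epimers), via silyl enol ether 10 (not isolated)
Conditions: [(Ph3P)CuH]6 (3 mol %), PhMe2SiH (1.2 equiv), toluene, 0 to 23 °C; then THF, NaHCO3, N-bromosuccinimide (1.3 equiv), −78 to 0 °C
Reagents that add atoms: N-bromosuccinimide, O=C1CCC(=O)N1Br; dimethylphenylsilane, C[SiH](C)c1ccccc1 (silyl group only in 10)
Why: Copper hydride-catalysed 1,4-hydrosilylation delivers hydride to C11 of the β-monosubstituted ring B enone much faster than to the β,β-disubstituted neopentyl C2 of the ring A enone, so the silyl enol ether forms regiospecifically as C9=C10 and its α-halogenation with N-bromosuccinimide places bromine on C10 only, the C10 configuration being irrelevant because that carbon becomes sp2 in step 5.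

Step 5
Reactants: 11 C10-bromo diketone
Product: 13 (6R)-2-bromo-7,11,11-trimethyl-9-oxospiro[5.5]undeca-2,7-dien-3-yl trifluoromethanesulfonate (C9–OTf, C9=C10–Br), via lithium bromoenolate 12 (not isolated)
Conditions: LiN(SiMe3)2 (1.05 equiv), THF, −78 °C; N-(5-chloro-2-pyridyl)bis(trifluoromethanesulfonimide) (1.2 equiv), −78 to −20 °C
Reagents that add atoms: N-(5-chloro-2-pyridyl)bis(trifluoromethanesulfonimide), FC(F)(F)S(=O)(=O)N(c1ccc(Cl)cn1)S(=O)(=O)C(F)(F)F; LiN(SiMe3)2, [Li+].C[Si](C)(C)[N-][Si](C)(C)C (lithium only in 12)
Why: In this enol triflate formation the amide base removes the most acidic proton, the one on C10 flanked by carbonyl and bromine (C8–H and the neopentyl C5–H are less acidic), at a temperature at which neither HBr loss nor Favorskii closure competes, and the reactive pyridyl triflimide sulfonylates the enolate oxygen already in the cold.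

Step 6
Reactants: 13 bromo enol triflate
Product: 14 (6R)-8-bromo-1,5,5,9-trimethylspiro[5.5]undeca-1,8-dien-3-one
Conditions: Me4Sn (1.3 equiv), PdCl2(PPh3)2 (5 mol %), LiCl (3 equiv), DMF, 60 °C
Reagents that add atoms: tetramethylstannane, C[Sn](C)(C)C
Why: Stille coupling of an enol triflate under LiCl/DMF conditions, which favour insertion into C–OTf over C–Br as known for 2-bromocycloalk-1-enyl triflates, installs the C9 methyl group, tolerates the ring A enone that a methyl cuprate or Grignard reagent would endanger, and should stop there because the remaining bromide sits on a tetrasubstituted alkene.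

Step 7
Reactants: 14 ring A enone
Product: 17 (6S)-4,8-dibromo-1,5,5,9-trimethylspiro[5.5]undeca-1,8-dien-3-one (new bromine on C5; C5 epimers), via lithium dienolate 15 (not isolated), via silyl dienol ether 16 (not isolated)
Conditions: LiN(iPr)2 (1.1 equiv), THF, −78 °C; Me3SiCl (1.3 equiv); then N-bromosuccinimide (1.05 equiv), −78 to 0 °C
Reagents that add atoms: N-bromosuccinimide, O=C1CCC(=O)N1Br; chlorotrimethylsilane, C[Si](C)(C)Cl (silyl group only in 16); LiN(iPr)2, [Li+].CC(C)[N-]C(C)C (lithium only in 15)
Why: Kinetic deprotonation of a 3-methylcyclohexenone occurs at the α′ carbon (C5), as with isophorone, rather than at the γ methyl group, and N-bromosuccinimide attacks the resulting 2-silyloxydiene at its terminal carbon C5 (α-halogenation of a silyl enol ether) while the vinyl bromide of ring B is too electron-poor to react, no facial preference being relied on because C5 is corrected in step 8.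

Step 8
Reactants: 17 C5-epimeric bromo enone
Product: 18 (4S,6S)-4,8-dibromo-1,5,5,9-trimethylspiro[5.5]undeca-1,8-dien-3-one (5S, bromine equatorial on the C11 face)
Conditions: DBU (0.1 equiv), MeCN, 23 °C; chromatography, minor epimer resubmitted
Reagents that add atoms: none
Why: Base-catalysed epimerisation of an α-bromo ketone through its enolate (C6 carries no hydrogen, so HBr cannot be lost) should settle on the 5S epimer, because ring A prefers the half-chair that keeps C11 pseudoequatorial beside the C2 methyl group, on the side of the flat sp2 carbon C10, and C7 pseudoaxial, and only the 5S bromide is equatorial in that half-chair whereas the 5R bromide is either 1,3-diaxial to C7H2 or forces the ring flip, a preference that the polar solvent reinforces.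

Step 9
Reactants: 18 (5S)-bromo enone
Product: 19 (3R,4S,6S)-4,8-dibromo-1,5,5,9-trimethylspiro[5.5]undeca-1,8-dien-3-ol (cis bromohydrin, 4R,5S)
Conditions: iBu2AlH (1.3 equiv), CH2Cl2, −78 °C; aq potassium sodium tartrate
Reagents that add atoms: none
Why: 1,2-Reduction of the enone by the bulky aluminium hydride takes place from the C7 face of C4, opposite to the pseudoaxial C6 methyl group that stands 1,3 to the carbonyl carbon, and therefore gives the pseudoaxial 4R alcohol cis to the equatorial bromine, which is the wrong C4 epimer but forms predictably, whereas direct formation of the equatorial alcohol would require hydride attack past that methyl group.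

Step 10
Reactants: 19 cis bromohydrin
Product: 20 (3S,4S,6S)-4,8-dibromo-1,5,5,9-trimethylspiro[5.5]undeca-1,8-dien-3-yl 4-nitrobenzoate
Conditions: 4-nitrobenzoic acid (3 equiv), PPh3 (3 equiv), diisopropyl azodicarboxylate (3 equiv), toluene, 0 to 23 °C
Reagents that add atoms: 4-nitrobenzoic acid, O=C(O)c1ccc(cc1)[N+](=O)[O-]
Why: The Mitsunobu reaction with the acidic 4-nitrobenzoic acid inverts the pseudoaxial allylic alcohol, the carboxylate entering from the open C7 face anti to the leaving group, and even an allyl cation pathway would be captured on that same face (the other is covered by the C6 methyl group and by bromine) and at C4 rather than at the congested tertiary C2, so that the 4S,5S trans arrangement results.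

Step 11
Reactants: 20 4-nitrobenzoate
Product: 21 (3S,4S,6S)-4,8-dibromo-1,5,5,9-trimethylspiro[5.5]undeca-1,8-dien-3-ol (target)
Conditions: K2CO3 (0.2 equiv), MeOH, 0 °C
Reagents that add atoms: none
Why: Carbonate-catalysed transesterification of the activated 4-nitrobenzoate is fast in the cold, and epoxide formation is not expected because the trans bromohydrin is diequatorial and its diaxial form would place bromine 1,3-diaxial to C11H2.

Compound list
1 | α-cyclocitral, racemic 2,6,6-trimethylcyclohex-2-ene-1-carbaldehyde | CC1=CCCC(C)(C)C1C=O | starting material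
2 | (R)-1-phenylethylamine | C[C@@H](N)c1ccccc1 | starting material
3 | (E)-N-[(2,6,6-trimethylcyclohex-2-en-1-yl)methylidene]-(1R)-1-phenylethanamine, both C1 epimers | CC1=CCCC(C)(C)C1/C=N/[C@H](C)c1ccccc1 | intermediate
4 | methyl vinyl ketone (but-3-en-2-one) | CC(=O)C=C | starting material
5 | secondary dienamine, N-[(2,6,6-trimethylcyclohex-2-en-1-ylidene)methyl]-(1R)-1-phenylethanamine, nitrogen on the C2 side | CC1=CCCC(C)(C)/C1=C/N[C@H](C)c1ccccc1 | intermediate (not isolated)
6 | keto aldimine, (1R)-1-phenylethylamine imine of 7 | CC1=CCCC(C)(C)[C@@]1(CCC(C)=O)/C=N/[C@H](C)c1ccccc1 | intermediate (not isolated)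
7 | (1R)-2,6,6-trimethyl-1-(3-oxobutyl)cyclohex-2-ene-1-carbaldehyde | CC1=CCCC(C)(C)[C@@]1(CCC(C)=O)C=O | intermediate (not isolated)
8 | (6R)-7,11,11-trimethylspiro[5.5]undeca-1,7-dien-3-one | CC1=CCCC(C)(C)[C@]12CCC(=O)C=C2 | intermediate
9 | (6R)-7,11,11-trimethylspiro[5.5]undeca-1,7-diene-3,9-dione | CC1=CC(=O)CC(C)(C)[C@]12CCC(=O)C=C2 | intermediate
10 | dimethyl(phenyl)silyl enol ether of the ring B ketone (C9–OSi, C9=C10), spiro centre as in 9 | CC1=CC(=O)CC(C)(C)[C@]12CCC(O[Si](C)(C)c3ccccc3)=CC2 | intermediate (not isolated)
11 | (6R)-2-bromo-7,11,11-trimethylspiro[5.5]undec-7-ene-3,9-dione, both C10 epimers | CC1=CC(=O)CC(C)(C)[C@]12CCC(=O)C(Br)C2 | intermediate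
12 | lithium enolate C9(OLi)=C10(Br) of 11 | CC1=CC(=O)CC(C)(C)[C@]12CCC([O-])=C(Br)C2.[Li+] | intermediate (not isolated)
13 | (6R)-2-bromo-7,11,11-trimethyl-9-oxospiro[5.5]undeca-2,7-dien-3-yl trifluoromethanesulfonate | CC1=CC(=O)CC(C)(C)[C@]12CCC(OS(=O)(=O)C(F)(F)F)=C(Br)C2 | intermediate
14 | (6R)-8-bromo-1,5,5,9-trimethylspiro[5.5]undeca-1,8-dien-3-one | CC1=CC(=O)CC(C)(C)[C@]12CCC(C)=C(Br)C2 | intermediate
15 | lithium cross-conjugated dienolate C4(OLi)=C5 of 14 | CC1=CC([O-])=CC(C)(C)[C@]12CCC(C)=C(Br)C2.[Li+] | intermediate (not isolated)
16 | trimethylsilyl dienol ether C4(OSiMe3)=C5 of 14 | CC1=CC(O[Si](C)(C)C)=CC(C)(C)[C@]12CCC(C)=C(Br)C2 | intermediate (not isolated)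
17 | (6S)-4,8-dibromo-1,5,5,9-trimethylspiro[5.5]undeca-1,8-dien-3-one, C5 epimers | CC1=CC(=O)C(Br)C(C)(C)[C@]12CCC(C)=C(Br)C2 | intermediate
18 | (4S,6S)-4,8-dibromo-1,5,5,9-trimethylspiro[5.5]undeca-1,8-dien-3-one | CC1=CC(=O)[C@@H](Br)C(C)(C)[C@]12CCC(C)=C(Br)C2 | intermediate
19 | (3R,4S,6S)-4,8-dibromo-1,5,5,9-trimethylspiro[5.5]undeca-1,8-dien-3-ol (cis bromohydrin) | CC1=C[C@@H](O)[C@@H](Br)C(C)(C)[C@]12CCC(C)=C(Br)C2 | intermediate
20 | (3S,4S,6S)-4,8-dibromo-1,5,5,9-trimethylspiro[5.5]undeca-1,8-dien-3-yl 4-nitrobenzoate | CC1=C[C@H](OC(=O)c3ccc(cc3)[N+](=O)[O-])[C@@H](Br)C(C)(C)[C@]12CCC(C)=C(Br)C2 | intermediate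
21 | (3S,4S,6S)-4,8-dibromo-1,5,5,9-trimethylspiro[5.5]undeca-1,8-dien-3-ol | CC1=C[C@H](O)[C@@H](Br)C(C)(C)[C@]12CCC(C)=C(Br)C2 | target

Total step count: 11
Longest linear sequence: 11 steps (1 to 21)

Steps most likely to fail

Step 2. Three things may go wrong.
- Bond formation at the crowded C1 may be too slow.
- Attack may drift to the open C3.
- Facial discrimination may be weak, because an aldehyde-derived enamine fixes neither its C11=C1 geometry nor the rotamer of the N-substituent as firmly as a ketone-derived one.

The fallback uses known chemistry, sets out from 1 and returns at 8. The C1–C7 bond is made by SN2 alkylation of a slim nitrile-stabilised carbanion, and the enantiomers are separated afterwards. Aldehyde 1 is converted with NH2OH·HCl and pyridine into α-cyclocitral oxime F1, which acetic anhydride dehydrates to 2,6,6-trimethylcyclohex-2-ene-1-carbonitrile F2. Deprotonation with LiN(iPr)2 (THF, DMPU, −78 °C) and alkylation at the α-carbon with 2-(2-iodoethyl)-2-methyl-1,3-dioxolane gives the quaternary nitrile ketal F3. iBu2AlH (toluene, −78 to 0 °C) followed by buffered hydrolysis of the aldimine gives the aldehyde ketal F4. Dilute HCl in THF frees the racemic keto aldehyde F5, which piperidinium acetate closes to the racemic spiro dienone F6. Preparative chromatography on a chiral stationary phase then supplies 8. A merely moderate enantiomeric purity from step 2 itself might also be raised later by recrystallising ester 20.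

Step 8. The equilibrium may not lie far enough on the side of the equatorial 5S bromide, or the base may slowly consume the bromo enone. The fallback replaces thermodynamic by kinetic control, sets out from 17 and returns at 18. LiN(SiMe3)2 (THF, −78 °C) converts both epimers into the lithium bromo dienolate F7. This is protonated irreversibly at −78 °C with the hindered 2,6-di-tert-butyl-4-methylphenol. The proton is expected to enter C5 anti to the pseudoaxial C6 methyl group, that is from the C7 face, which pushes bromine onto the C11 face.

Step 5. Enolisation may occur towards C8 instead of C10, or HBr may be lost. The fallback generates the bromo enolate regiospecifically instead of by deprotonation, sets out from 9 and returns at 12 and thus at 13. Br2 (1 equiv, CH2Cl2, −78 to 0 °C) should add to the less hindered disubstituted C10=C11 bond to give the 10,11-dibromide F8. Et3N then removes HBr to give the ring B 2-bromo enone F9. Conjugate hydride delivery to C11 of this more electrophilic enone (Li[HB(sBu)3], 1 equiv, THF, −78 °C) produces enolate 12 with its double bond necessarily between C9 and C10. The same triflimide is then added.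

Further compounds
F1 | step 2 | α-cyclocitral oxime | CC1=CCCC(C)(C)C1C=NO
F2 | step 2 | 2,6,6-trimethylcyclohex-2-ene-1-carbonitrile (racemic) | CC1=CCCC(C)(C)C1C#N
F3 | step 2 | 2,6,6-trimethyl-1-[2-(2-methyl-1,3-dioxolan-2-yl)ethyl]cyclohex-2-ene-1-carbonitrile (racemic) | CC1=CCCC(C)(C)C1(C#N)CCC1(C)OCCO1
F4 | step 2 | 2,6,6-trimethyl-1-[2-(2-methyl-1,3-dioxolan-2-yl)ethyl]cyclohex-2-ene-1-carbaldehyde (racemic) | CC1=CCCC(C)(C)C1(C=O)CCC1(C)OCCO1
F5 | step 2 | racemic 2,6,6-trimethyl-1-(3-oxobutyl)cyclohex-2-ene-1-carbaldehyde | CC1=CCCC(C)(C)C1(C=O)CCC(C)=O
F6 | step 2 | racemic 7,11,11-trimethylspiro[5.5]undeca-1,7-dien-3-one | CC1=CCCC(C)(C)C12CCC(=O)C=C2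
F7 | step 8 | lithium bromo dienolate C4(OLi)=C5(Br) of 17 | CC1=CC([O-])=C(Br)C(C)(C)[C@]12CCC(C)=C(Br)C2.[Li+]
F8 | step 5 | 10,11-dibromide of 9 (1,2-dibromo-7,11,11-trimethylspiro[5.5]undec-7-ene-3,9-dione) | CC1=CC(=O)CC(C)(C)[C@]12CCC(=O)C(Br)C2Br
F9 | step 5 | ring B 2-bromo enone (2-bromo-7,11,11-trimethylspiro[5.5]undeca-1,7-diene-3,9-dione) | CC1=CC(=O)CC(C)(C)[C@]12CCC(=O)C(Br)=C2
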